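A one-step reaction has one clock, but this scheme has several, so each constant is read here as a time or rate at the charged amounts.

    initiator → 2 initiating radical (k1 = 9.5 × 10⁻⁵ s⁻¹)
    substrate + initiating radical → capped initiator + first chain carrier (k2 = 1.9 × 10⁶ M⁻¹ s⁻¹)
    partner + first chain carrier → target + second chain carrier (k3 = 90000 M⁻¹ s⁻¹)
    substrate + second chain carrier → by-product + first chain carrier (k4 = 2.4 × 10⁵ M⁻¹ s⁻¹)
    2 first chain carrier → ended chains A (k5 = 1.1 × 10⁸ M⁻¹ s⁻¹)
    2 second chain carrier → ended chains B (k6 = 4 × 10⁸ M⁻¹ s⁻¹)
    partner → decomposed reagent (k7 = 6.1 × 10⁻⁵ s⁻¹)
    second chain carrier + radical scavenger → ended chains C (k8 = 6.7 × 10⁸ M⁻¹ s⁻¹)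

in all of them: initiator 0.20 mM; radical scavenger 40 µM

| charge | substrate | partner | time | remark |
|---|---|---|---|---|
| south-east | 20 mM | 22.0 mM | 25 min | everything together in a closed stirred flask, run for 25 min |
| west | 20 mM | 22.0 mM (fed, over 25.0 min) | 25 min | a stirred flask in which partner is dosed at a steady rate over 25.0 min without added volume, worked up at 25 min |
| north | 20 mM | 22.0 mM |  | a single well-mixed tank run continuously and read at steady state, 25 min in it on average |
| south-west | 20 mM (fed, over 25.0 min) | 22.0 mM | 25 min | all but substrate at the start; substrate goes in evenly over 25.0 min, the run ends at 25 min |

* the set-up with the highest amount of target at the outlet or at the end, in percent of the substrate put in ("none" if the first two lie within 2 percentage points) (south-east / west / north / south-west / none)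
* amount of target at the outlet or at the end, in percent of the substrate put in, south-east
* amount of target at the outlet or at the end, in percent of the substrate put in, west
* amount of target at the outlet or at the end, in percent of the substrate put in, north
* amount of target at the outlet or at the end, in percent of the substrate put in, south-west

- in percentages every species weighs as the substrate in it: one ended chains A counts as two
- a step written with two of one species runs at k times the square of its concentration and takes two of it each time
- the stated concentrations are those of everything mixed, before any reaction; amounts are the same in each set-up
- the feed brings no volume worth counting
- run time (south-east): 25 min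

The initiator has a half-life of 122 min, so in 25 min it sheds 13.3% of its charge and radicals arrive as a trickle. Each initiating radical meets substrate at 38000 s⁻¹ and becomes first chain carrier, which meets partner at 1980 s⁻¹ and gives target and second chain carrier. But that carrier meets substrate at 4800 s⁻¹ and scavenger at 26800 s⁻¹, faster, so at the charged amounts 15.2% of them carry on.

In south-east the chain therefore waits until the initiator has shed 10.0% of its charge, two radicals per initiator. That wait is the lag, or induction period: 18.5 min, the time the initiator needs to supply radicals equal to the scavenger charge. In south-east it leaves a quarter of the run.

After the lag, at charged amounts, steps 5 and 6 balance the radical supply and target grows by 0.0582 min⁻¹ as a fraction of the substrate charge. The window thus gives 37.8%, a mark south-east stays under as partner and substrate fall.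

I reckon the same lag for west and south-west, with 74.0% of the dose in when it ends, so I place both below south-east. In north, scavenger enters steadily at 80.2% of the radical supply, less than the supply, so I reckon on a chain running there at steady state. Held at charged amounts, the rate goes with the square root of the remaining supply, which is worth 11.1 min at full rate, more than the 6.50 min window, so I place north first.

The forecast gives 30.5% for south-east, 28.6% for west, 38.5% for north and 28.8% for south-west, names north best, and holds that “the chain barely runs until the scavenger is gone”.

The simulation gives 30.4%, 28.4%, 38.6% and 28.8% in that order, with north best.

South-east reaches its 30.4% in 25 min; set against the reckoned lag of 18.5 min, that is a mean of 0.0468 min⁻¹ over the window against 0.0582 min⁻¹ at charged amounts. In south-west, scavenger raised alone to 42.8 µM gives a reckoned lag of 19.9 min, taking 1.40 min off the window, and the answer there has moved from 28.8% by 5 points.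

(The constants stand for no real mixture; the rest is arithmetic.)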